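The cyclobutane is seen as a masked succinate: ring carbon C-1 (carrying the CH2 link to the quaternary centre) and ring carbon C-2 (carrying the isopropenyl group) are both α to carbons that can be drawn as carbonyls. Their bond, a union of two like-polarity α-carbons, is made by intramolecular oxidative coupling of the bis-enolate of an open-chain 3,3-dimethyladipoyl bis(oxazolidinone). This single operation closes the four-membered ring and sets both ring stereocentres, trans, under auxiliary control. The derived aldehyde is grafted onto a dihydroxychromanone, the hexanoic arm is added by iminium catalysis, and a dearomatising prenylation builds the quaternary centre last.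

Key step: step 3

Assumption: the sense of induction of the chiral palladium catalyst in step 14 cannot be read from a simple model for a planar prochiral nucleophile; the ligand enantiomer to be used is the one that gives the (6R) quaternary carbon.

Step 1
Reactants: 1 4,4-dimethylcyclohexene
Product: 2 3,3-dimethylhexanedioic acid
Conditions: RuCl3·xH2O (2 mol %), NaIO4 (4.2 equiv), EtOAc/MeCN/H2O, rt
Reagents that add atoms: sodium periodate [Na+].[O-]I(=O)(=O)=O; water O
Why: Ruthenium tetroxide formed in situ cleaves the ring C=C bond and oxidises both termini to carboxylic acids (RuCl3/NaIO4 oxidative alkene cleavage); no stereocentre is involved.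

Step 2
Reactants: 2 3,3-dimethylhexanedioic acid; 3 (S)-4-benzyl-1,3-oxazolidin-2-one (2.1 equiv)
Product: 5 (4S,4'S)-3,3'-(3,3-dimethylhexanedioyl)bis(4-benzyl-1,3-oxazolidin-2-one), via bis(pivalic) mixed anhydride 4 (not isolated)
Conditions: PivCl (2.2 equiv), Et3N (5 equiv), THF, −20 °C; then LiCl (2.2 equiv) and 3, −20 °C → rt
Reagents that add atoms: none
Why: The mixed anhydride acylates the LiCl-activated oxazolidinone nitrogen at the less hindered carbonyl (one-pot N-acylation of oxazolidinone auxiliaries), and both (S) centres are brought in with the auxiliary.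

Step 3
Reactants: 5 (4S,4'S)-3,3'-(3,3-dimethylhexanedioyl)bis(4-benzyl-1,3-oxazolidin-2-one)
Product: 7 (4S,4'S)-3,3'-{[(1R,2S)-3,3-dimethylcyclobutane-1,2-diyl]dicarbonyl}bis(4-benzyl-1,3-oxazolidin-2-one), via dilithium bis-enolate 6 (not isolated)
Conditions: LDA (2.2 equiv), THF, −78 °C; then CuCl2 (2.5 equiv, added in DMF), −78 → 0 °C, 0.01 M
Reagents that add atoms: none
Why: Double deprotonation gives the bis-(Z)-lithium enolate 6; divalent copper oxidises one enolate to an α-carbonyl radical (or copper enolate) that is captured by the second enolate carbon, and a second one-electron oxidation delivers the 1,4-dicarbonyl, so two nucleophilic α-carbons are joined. The closest known reactions are the oxidative homocoupling of lithium enolates of N-acyloxazolidinones to 2,3-disubstituted succinates and the oxidative cyclisation of diester dienolates to cycloalkane-1,2-dicarboxylates. The four-membered ring closes by bonding C-2 to C-5 of the hexanedioyl chain (a 4-exo attack of the radical on the enolate double bond), helped by the gem-dimethyl group. Each new stereocentre is controlled by its own auxiliary: the benzyl group shields one face of the chelated Z-enolate in the sense known from oxazolidinone enolate alkylations, and for the (S,S) pair both preferences coincide in the trans-(1R,2S) product (matched double induction). The step needs ring closure to win over intermolecular coupling, which high dilution and the Thorpe–Ingold effect should secure, and it needs a product that does not epimerise, which allylic strain in the α-branched imides ensures.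

Step 4
Reactants: 7 (4S,4'S)-3,3'-{[(1R,2S)-3,3-dimethylcyclobutane-1,2-diyl]dicarbonyl}bis(4-benzyl-1,3-oxazolidin-2-one)
Product: 8 (S)-4-benzyl-3-{[(1S,2R)-2-(hydroxymethyl)-4,4-dimethylcyclobutyl]carbonyl}-1,3-oxazolidin-2-one
Conditions: LiBH4 (1.05 equiv), H2O (1.05 equiv), Et2O, 0 °C
Reagents that add atoms: none
Why: Reductive removal of an oxazolidinone auxiliary with LiBH4 gives the primary alcohol, and one equivalent should take only the imide on the ring carbon next to CH2, because the other imide carbonyl is screened by the adjacent gem-dimethyl carbon; no stereocentre is touched.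

Step 5
Reactants: 8 (S)-4-benzyl-3-{[(1S,2R)-2-(hydroxymethyl)-4,4-dimethylcyclobutyl]carbonyl}-1,3-oxazolidin-2-one
Product: 10 (1S,2R)-2-(hydroxymethyl)-4,4-dimethylcyclobutane-1-carboxylic acid, via peroxy acid 9 (not isolated)
Conditions: LiOH·H2O (2 equiv), 30% H2O2 (4 equiv), THF/H2O, 0 °C → rt; then aq. Na2SO3; HCl to pH 2
Reagents that add atoms: hydrogen peroxide OO
Why: Hydroperoxide attacks the exocyclic carbonyl even of hindered imides (LiOH/H2O2 auxiliary cleavage), sulfite reduces the peracid, and the α-centre is not epimerised under these conditions.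

Step 6
Reactants: 10 (1S,2R)-2-(hydroxymethyl)-4,4-dimethylcyclobutane-1-carboxylic acid
Product: 12 1-[(1S,2R)-2-(hydroxymethyl)-4,4-dimethylcyclobutyl]ethan-1-one, via trilithium gem-diolate 11 (not isolated)
Conditions: MeLi (4 equiv), THF, 0 °C → rt; inverse quench into cold aq. HCl
Reagents that add atoms: methyllithium [Li]C
Why: Methyllithium adds once to the lithium carboxylate to give a stable gem-dialkoxide that collapses to the methyl ketone only on work-up (ketone synthesis from carboxylic acids and organolithiums), and the trans arrangement is the thermodynamically preferred one in any case.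

Step 7
Reactants: 12 1-[(1S,2R)-2-(hydroxymethyl)-4,4-dimethylcyclobutyl]ethan-1-one
Product: 13 [(1R,2R)-3,3-dimethyl-2-(prop-1-en-2-yl)cyclobutyl]methanol
Conditions: Ph3PCH3Br (3 equiv), KOtBu (3 equiv), THF, 0 °C → reflux
Reagents that add atoms: methyltriphenylphosphonium bromide C[P+](c1ccccc1)(c1ccccc1)c1ccccc1.[Br-]
Why: Wittig methylenation with the non-stabilised ylide converts the hindered methyl ketone into the isopropenyl group, and the α-centre can only equilibrate towards the desired, more stable trans isomer.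

Step 8
Reactants: 13 [(1R,2R)-3,3-dimethyl-2-(prop-1-en-2-yl)cyclobutyl]methanol
Product: 14 (1R,2R)-3,3-dimethyl-2-(prop-1-en-2-yl)cyclobutane-1-carbaldehyde
Conditions: Dess–Martin periodinane (1.2 equiv), CH2Cl2, 0 °C → rt
Reagents that add atoms: none
Why: Dess–Martin oxidation takes the primary alcohol to the aldehyde under neutral conditions without touching the alkene, and the α-stereocentre stays in its more stable trans arrangement.

Step 9
Reactants: 15 phloroglucinol; 16 3-methylbut-2-enoic acid
Product: 18 5,7-dihydroxy-2,2-dimethylchroman-4-one, via aryl enone 17 (not isolated)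
Conditions: P2O5 in MeSO3H (as solvent), 70 °C
Reagents that add atoms: none
Why: Friedel–Crafts acylation of the symmetric triphenol followed by intramolecular oxa-Michael addition of an ortho hydroxyl gives the 2,2-dimethylchromanone; the symmetry of phloroglucinol leaves no regiochemical choice and no stereocentre arises.

Step 10
Reactants: 18 5,7-dihydroxy-2,2-dimethylchroman-4-one (1.5 equiv); 14 (1R,2R)-3,3-dimethyl-2-(prop-1-en-2-yl)cyclobutane-1-carbaldehyde
Product: 20 6-{[(1S,2R)-3,3-dimethyl-2-(prop-1-en-2-yl)cyclobutyl]methyl}-5,7-dihydroxy-2,2-dimethylchroman-4-one, via ortho-quinone methide 19 (not isolated)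
Conditions: L-proline (20 mol %), Hantzsch ester (diethyl 2,6-dimethyl-1,4-dihydropyridine-3,5-dicarboxylate, 1.2 equiv), CH2Cl2, rt
Reagents that add atoms: none
Why: Organocatalytic three-component reductive alkylation (Knoevenagel condensation to an ortho-quinone methide, then hydride transfer from the Hantzsch ester) should occur at C-6, the only ring carbon flanked by two free hydroxyls and hence the 1,3-dicarbonyl-like position, and both cyclobutane stereocentres are carried through unchanged.

Step 11
Reactants: 20 6-{[(1S,2R)-3,3-dimethyl-2-(prop-1-en-2-yl)cyclobutyl]methyl}-5,7-dihydroxy-2,2-dimethylchroman-4-one; 21 (E)-hex-2-enal (1.5 equiv)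
Product: 23 (10R)-6-{[(1S,2R)-3,3-dimethyl-2-(prop-1-en-2-yl)cyclobutyl]methyl}-5,8-dihydroxy-2,2-dimethyl-10-propyl-2,3,9,10-tetrahydro-4H,8H-pyrano[2,3-f]chromen-4-one, via open-chain aldehyde 22 (not isolated)
Conditions: (S)-2-[diphenyl(trimethylsilyloxy)methyl]pyrrolidine (20 mol %), PhCO2H (20 mol %), toluene, 0 °C → rt
Reagents that add atoms: none
Why: Iminium-catalysed Friedel–Crafts-type Michael addition of the only remaining aromatic CH (C-8) and hemiacetal closure onto the 7-hydroxyl give the lactol, the arene adding to the β-carbon of the E-configured iminium ion on the face opposite to the bulky diphenyl(silyloxy)methyl group, which corresponds to the (R) centre.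

Step 12
Reactants: 23 (10R)-lactol
Product: 24 (10R)-6-{[(1S,2R)-3,3-dimethyl-2-(prop-1-en-2-yl)cyclobutyl]methyl}-5-hydroxy-2,2-dimethyl-10-propyl-2,3,9,10-tetrahydro-4H,8H-pyrano[2,3-f]chromene-4,8-dione
Conditions: tetrapropylammonium perruthenate (n-Pr4N)[RuO4] (5 mol %), N-methylmorpholine N-oxide (1.5 equiv), 4 Å molecular sieves, CH2Cl2, rt
Reagents that add atoms: none
Why: Ley–Griffith oxidation of the lactol to the lactone is neutral and should leave the isopropenyl group, the chelated phenol and all stereocentres untouched.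

Step 13
Reactants: 24 (10R)-lactone
Product: 25 (3R)-3-[6-{[(1S,2R)-3,3-dimethyl-2-(prop-1-en-2-yl)cyclobutyl]methyl}-5,7-dihydroxy-2,2-dimethyl-4-oxochroman-8-yl]hexanoic acid
Conditions: LiOH (3 equiv), THF/H2O, 0 °C; cold dilute HCl to pH 3; used at once
Reagents that add atoms: lithium hydroxide [Li+].[OH-]
Why: Saponification of the aryl ester (lactone) is fast under mild hydroxide conditions that should neither open the chromanone ring nor epimerise the benzylic centre, and it frees the second hydroxyl next to C-6.

Step 14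
Reactants: 25 (3R)-seco acid; 26 3-methylbut-2-en-1-yl acetate (prenyl acetate, 1.2 equiv)
Product: 27 (3R)-3-[(6R)-6-{[(1S,2R)-3,3-dimethyl-2-(prop-1-en-2-yl)cyclobutyl]methyl}-5-hydroxy-2,2-dimethyl-6-(3-methylbut-2-en-1-yl)-4,7-dioxo-3,4,6,7-tetrahydro-2H-chromen-8-yl]hexanoic acid
Conditions: Pd2(dba)3·CHCl3 (2.5 mol %), trans-N,N'-bis[2-(diphenylphosphino)benzoyl]cyclohexane-1,2-diamine (7.5 mol %, the enantiomer that delivers (6R)-27), Cs2CO3 (2.2 equiv), THF, 0 °C → rt; dilute HCl work-up
Reagents that add atoms: none
Why: In this Tsuji–Trost-type dearomatising allylic alkylation the zerovalent palladium complex ionises prenyl acetate and the soft enolate carbon C-6, flanked by two oxygens, attacks the unsubstituted allyl terminus, the chiral pocket of the ligand selecting the face of the planar nucleophile (catalyst control over the remote substrate centres) to set the (6R) quaternary carbon while reversible O-prenylation funnels into the C–C product.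

Compound list

1 | 4,4-dimethylcyclohexene | CC1(C)CCC=CC1 | starting material
2 | 3,3-dimethylhexanedioic acid | OC(=O)CC(C)(C)CCC(=O)O | intermediate
3 | (S)-4-benzyl-1,3-oxazolidin-2-one | O=C1OC[C@H](Cc2ccccc2)N1 | starting material
4 | 3,3-dimethylhexanedioic bis(pivalic) anhydride | CC(C)(C)C(=O)OC(=O)CC(C)(C)CCC(=O)OC(=O)C(C)(C)C | intermediate (not isolated)
5 | (4S,4'S)-3,3'-(3,3-dimethylhexanedioyl)bis(4-benzyl-1,3-oxazolidin-2-one) | O=C(CC(C)(C)CCC(=O)N1[C@@H](Cc2ccccc2)COC1=O)N1[C@@H](Cc2ccccc2)COC1=O | intermediate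
6 | dilithium bis-(Z)-enolate of 5 | [Li+].[Li+].[O-]/C(=C\CC(C)(C)/C=C(\[O-])N1[C@@H](Cc2ccccc2)COC1=O)N1[C@@H](Cc2ccccc2)COC1=O | intermediate (not isolated)
7 | (4S,4'S)-3,3'-{[(1R,2S)-3,3-dimethylcyclobutane-1,2-diyl]dicarbonyl}bis(4-benzyl-1,3-oxazolidin-2-one), trans | O=C([C@H]1[C@H](C(=O)N2[C@@H](Cc3ccccc3)COC2=O)CC1(C)C)N1[C@@H](Cc2ccccc2)COC1=O | intermediate
8 | (S)-4-benzyl-3-{[(1S,2R)-2-(hydroxymethyl)-4,4-dimethylcyclobutyl]carbonyl}-1,3-oxazolidin-2-one | O=C([C@H]1[C@H](CO)CC1(C)C)N1[C@@H](Cc2ccccc2)COC1=O | intermediate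
9 | (1S,2R)-2-(hydroxymethyl)-4,4-dimethylcyclobutane-1-carboperoxoic acid | OOC(=O)[C@H]1[C@H](CO)CC1(C)C | intermediate (not isolated)
10 | (1S,2R)-2-(hydroxymethyl)-4,4-dimethylcyclobutane-1-carboxylic acid | OC(=O)[C@H]1[C@H](CO)CC1(C)C | intermediate
11 | trilithium salt of 1-[(1S,2R)-2-(hydroxymethyl)-4,4-dimethylcyclobutyl]ethane-1,1-diol | [Li]OC(C)(O[Li])[C@H]1[C@H](CO[Li])CC1(C)C | intermediate (not isolated)
12 | 1-[(1S,2R)-2-(hydroxymethyl)-4,4-dimethylcyclobutyl]ethan-1-one | CC(=O)[C@H]1[C@H](CO)CC1(C)C | intermediate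
13 | [(1R,2R)-3,3-dimethyl-2-(prop-1-en-2-yl)cyclobutyl]methanol | C=C(C)[C@H]1[C@H](CO)CC1(C)C | intermediate
14 | (1R,2R)-3,3-dimethyl-2-(prop-1-en-2-yl)cyclobutane-1-carbaldehyde | C=C(C)[C@H]1[C@H](C=O)CC1(C)C | intermediate
15 | phloroglucinol (benzene-1,3,5-triol) | Oc1cc(O)cc(O)c1 | starting material
16 | 3-methylbut-2-enoic acid | CC(C)=CC(=O)O | starting material
17 | 3-methyl-1-(2,4,6-trihydroxyphenyl)but-2-en-1-one | CC(C)=CC(=O)c1c(O)cc(O)cc1O | intermediate (not isolated)
18 | 5,7-dihydroxy-2,2-dimethylchroman-4-one | CC1(C)CC(=O)c2c(O)cc(O)cc2O1 | intermediate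
19 | 6-{[(1S,2R)-3,3-dimethyl-2-(prop-1-en-2-yl)cyclobutyl]methylidene}-5-hydroxy-2,2-dimethyl-2,3-dihydrochromene-4,7(6H)-dione (ortho-quinone methide) | C=C(C)[C@H]1[C@H](C=C2C(=O)C=C3OC(C)(C)CC(=O)C3=C2O)CC1(C)C | intermediate (not isolated)
20 | 6-{[(1S,2R)-3,3-dimethyl-2-(prop-1-en-2-yl)cyclobutyl]methyl}-5,7-dihydroxy-2,2-dimethylchroman-4-one | C=C(C)[C@H]1[C@H](Cc2c(O)c3C(=O)CC(C)(C)Oc3cc2O)CC1(C)C | intermediate
21 | (E)-hex-2-enal | CCC/C=C/C=O | starting material
22 | (3R)-3-[6-{[(1S,2R)-3,3-dimethyl-2-(prop-1-en-2-yl)cyclobutyl]methyl}-5,7-dihydroxy-2,2-dimethyl-4-oxochroman-8-yl]hexanal | C=C(C)[C@H]1[C@H](Cc2c(O)c3C(=O)CC(C)(C)Oc3c([C@H](CCC)CC=O)c2O)CC1(C)C | intermediate (not isolated)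
23 | (10R)-6-{[(1S,2R)-3,3-dimethyl-2-(prop-1-en-2-yl)cyclobutyl]methyl}-5,8-dihydroxy-2,2-dimethyl-10-propyl-2,3,9,10-tetrahydro-4H,8H-pyrano[2,3-f]chromen-4-one (lactol, both C-8 anomers) | C=C(C)[C@H]1[C@H](Cc2c(O)c3C(=O)CC(C)(C)Oc3c3c2OC(O)C[C@H]3CCC)CC1(C)C | intermediate
24 | (10R)-6-{[(1S,2R)-3,3-dimethyl-2-(prop-1-en-2-yl)cyclobutyl]methyl}-5-hydroxy-2,2-dimethyl-10-propyl-2,3,9,10-tetrahydro-4H,8H-pyrano[2,3-f]chromene-4,8-dione (lactone) | C=C(C)[C@H]1[C@H](Cc2c(O)c3C(=O)CC(C)(C)Oc3c3c2OC(=O)C[C@H]3CCC)CC1(C)C | intermediate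
25 | (3R)-3-[6-{[(1S,2R)-3,3-dimethyl-2-(prop-1-en-2-yl)cyclobutyl]methyl}-5,7-dihydroxy-2,2-dimethyl-4-oxochroman-8-yl]hexanoic acid | C=C(C)[C@H]1[C@H](Cc2c(O)c3C(=O)CC(C)(C)Oc3c([C@H](CCC)CC(=O)O)c2O)CC1(C)C | intermediate
26 | 3-methylbut-2-en-1-yl acetate (prenyl acetate) | CC(=O)OCC=C(C)C | starting material
27 | (3R)-3-[(6R)-6-{[(1S,2R)-3,3-dimethyl-2-(prop-1-en-2-yl)cyclobutyl]methyl}-5-hydroxy-2,2-dimethyl-6-(3-methylbut-2-en-1-yl)-4,7-dioxo-3,4,6,7-tetrahydro-2H-chromen-8-yl]hexanoic acid | C=C(C)[C@H]1[C@H](C[C@]2(CC=C(C)C)C(=O)C([C@H](CCC)CC(=O)O)=C3OC(C)(C)CC(=O)C3=C2O)CC1(C)C | target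

Total step count: 14. Longest linear sequence: 13 steps (steps 1–8 and 10–14); step 9 is a one-step branch.

Steps most likely to fail

Step 3 (oxidative ring closure). Intermolecular coupling and proton return of the hindered dienolate may outrun closure of the strained ring, and the two bulky auxiliaries may hold back conversion. The fallback closes the same bond on the small diester and secures the absolute configuration by resolution. It sets out from 2: Fischer esterification (MeOH, H2SO4) should give dimethyl 3,3-dimethylhexanedioate F1. Treatment with LDA (2.2 equiv) and then I2 (1 equiv) should iodinate one enolate carbon, which the second enolate displaces in a 4-exo-tet closure, and equilibration with NaOMe should give the racemic trans-diester F2. Saponification with LiOH leads to the racemic trans-diacid F3, which is resolved by crystallisation of a diastereomeric salt with one enantiomer of 1-phenylethylamine to the (1R,2S)-diacid F4. Its bis(pivalic) mixed anhydride F5 acylates 3 under the conditions of step 2, and the route is rejoined at 7.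

Step 14 (dearomatising prenylation). Facial discrimination at the planar C-6 nucleophile by the chiral catalyst may be poor, and O-prenylation of the phenoxide or carboxylate may compete. The fallback gives up catalyst control and relies on separation. It sets out from 25: the trianion formed in aqueous KOH is C-alkylated with prenyl bromide at 0 °C (classical C-prenylation of acylphloroglucinols in water), which should give 27 together with its (6S)-epimer F6. The two are diastereomers and are separated by preparative HPLC, so the fallback ends at 27.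

Step 4 (mono-reduction). Discrimination between the two imide carbonyls may be insufficient, leading to over-reduction to the diol or to endocyclic attack on the hindered auxiliary. The fallback differentiates carboxyl groups instead of imides and then uses functional-group chemoselectivity. It sets out from 7: exhaustive cleavage with LiOH/H2O2 should give the (1R,2S)-diacid F4 described above. Fischer esterification under kinetic control (MeOH, catalytic H2SO4, rt) should esterify only the carboxyl on the ring carbon next to CH2 and give the mono-methyl ester F7. LiBH4 reduces the ester but not the lithium carboxylate, and the route is rejoined at 10.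

Further compounds

F1 | step 3 | dimethyl 3,3-dimethylhexanedioate | COC(=O)CC(C)(C)CCC(=O)OC
F2 | step 3 | racemic dimethyl trans-3,3-dimethylcyclobutane-1,2-dicarboxylate (both enantiomers) | COC(=O)[C@H]1[C@H](C(=O)OC)CC1(C)C.COC(=O)[C@@H]1[C@@H](C(=O)OC)CC1(C)C
F3 | step 3 | racemic trans-3,3-dimethylcyclobutane-1,2-dicarboxylic acid (both enantiomers) | OC(=O)[C@H]1[C@H](C(=O)O)CC1(C)C.OC(=O)[C@@H]1[C@@H](C(=O)O)CC1(C)C
F4 | step 3 | (1R,2S)-3,3-dimethylcyclobutane-1,2-dicarboxylic acid | OC(=O)[C@H]1[C@H](C(=O)O)CC1(C)C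
F5 | step 3 | (1R,2S)-3,3-dimethylcyclobutane-1,2-dicarboxylic bis(pivalic) anhydride | CC(C)(C)C(=O)OC(=O)[C@H]1[C@H](C(=O)OC(=O)C(C)(C)C)CC1(C)C
F6 | step 14 | (3R)-3-[(6S)-6-{[(1S,2R)-3,3-dimethyl-2-(prop-1-en-2-yl)cyclobutyl]methyl}-5-hydroxy-2,2-dimethyl-6-(3-methylbut-2-en-1-yl)-4,7-dioxo-3,4,6,7-tetrahydro-2H-chromen-8-yl]hexanoic acid | C=C(C)[C@H]1[C@H](C[C@@]2(CC=C(C)C)C(=O)C([C@H](CCC)CC(=O)O)=C3OC(C)(C)CC(=O)C3=C2O)CC1(C)C
F7 | step 4 | (1S,2R)-2-(methoxycarbonyl)-4,4-dimethylcyclobutane-1-carboxylic acid | OC(=O)[C@H]1[C@H](C(=O)OC)CC1(C)C
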